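**Plan**

- Retrosynthetic cuts, in order: the fifteen O–benzyl bonds; the lactone bond between the bridging galloyl carbonyl and O3 of the lower flavan; C4–C4a of the upper flavan; C4(upper)–C8(lower); the C3–O galloyl ester; the benzylic C2–O1 aryl ether; C2–C3 of the upper unit; the diaryl ether between C2' of upper ring B and O3 of the bridging gallate.
- Enabling feature: upper C4 is a methine bonded to two aryl carbons (C4a of upper ring A, C8 of lower ring A) and adjacent to the acyloxy-bearing C3. Its cation is stabilized by the 5,7,8a-trioxygenated lower ring A, so upper ring C can be closed last, at C4–C4a, from an aryl ether already sitting on O1.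
- Forward order: diaryl ether → C2–C3 (alkoxyallylboration of the ring B aldehyde) → O1–aryl bond → C3 gallate → C4 aldehyde → C4–C8 bond to the intact lower flavan → closure of upper ring C (upper rings A and C become a chroman here) → 16-membered lactone → debenzylation.
- Stereochemistry: lower 2R,3R is bought with (−)-epigallocatechin. Upper C2 and C3 come from the (+)-α-pinene-derived borane (Si-face attack; the Z-alkoxyallyl group in a chair transition state gives the syn pair, i.e. 2,3-cis), and the C2–O bond is kept through the O-arylation. Upper C4 is set in the ring closure, trans to the C3 gallate.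

Key step: step 15

Assumption: the stereodescriptors of the SMILES are taken literally, i.e. upper unit 2R,3R,4R (2,3-cis, 3,4-trans, 4β→8 linkage) and lower unit 2R,3R; carbinol 24 is used as the mixture of its two C4 epimers.

Abbreviations: Bn = benzyl; TMSE = 2-(trimethylsilyl)ethyl; TBS = tert-butyldimethylsilyl; TES = triethylsilyl; MOM = methoxymethyl; Ipc = isopinocampheyl; ArB = 3,4,5-tris(benzyloxy)-2-{2,3-bis(benzyloxy)-5-[(TMSE-oxy)carbonyl]phenoxy}phenyl (upper ring B carrying the bridging gallate as its TMSE ester).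

**Route**

Step 1
Reactants: 1 gallic acid
Product: 2 2-(trimethylsilyl)ethyl 3,4,5-trihydroxybenzoate
Conditions: Cl3CC(=NH)OCH2CH2SiMe3 (1.5 equiv), THF/toluene, 80 °C
Reagents that add atoms: 2-(trimethylsilyl)ethyl 2,2,2-trichloroacetimidate, C[Si](C)(C)CCOC(=N)C(Cl)(Cl)Cl
Why: Promoter-free esterification with a trichloroacetimidate, in which the carboxylic acid protonates the imidate and the carboxylate collects the silicon-stabilized alkyl group while the much less acidic phenols are left alone.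

Step 2
Reactants: 2 2-(trimethylsilyl)ethyl 3,4,5-trihydroxybenzoate
Product: 3 2-(trimethylsilyl)ethyl 3,4-bis(benzyloxy)-5-hydroxybenzoate
Conditions: BnBr (2.0 equiv), K2CO3 (2.0 equiv), DMF, 0 °C → rt, argon
Reagents that add atoms: benzyl bromide, BrCc1ccccc1
Why: Williamson etherification under acidity control, in which the 4-hydroxyl para to the ester reacts first and one of the two equivalent meta hydroxyls second, so that two equivalents of halide should stop at the 3,4-diether, to be separated from mono- and triether by chromatography.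

Step 3
Reactants: 4 3,4,5-tris(benzyloxy)benzaldehyde
Product: 5 2-bromo-3,4,5-tris(benzyloxy)benzaldehyde
Conditions: NBS (1.05 equiv), MeCN, rt
Reagents that add atoms: N-bromosuccinimide, O=C1CCC(=O)N1Br
Why: Electrophilic aromatic bromination at one of the two equivalent free positions, each activated by an ortho and a para benzyloxy group.

Step 4
Reactants: 3 2-(trimethylsilyl)ethyl 3,4-bis(benzyloxy)-5-hydroxybenzoate; 5 2-bromo-3,4,5-tris(benzyloxy)benzaldehyde
Product: 6 ArB-CHO (2-(trimethylsilyl)ethyl 3,4-bis(benzyloxy)-5-[2,3,4-tris(benzyloxy)-6-formylphenoxy]benzoate)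
Conditions: CuI (20 mol%), picolinic acid (40 mol%), K3PO4 (2 equiv), DMSO, 90 °C
Reagents that add atoms: none
Why: Ullmann diaryl ether synthesis under conditions developed for hindered partners, in which the ortho-formyl group assists activation of the aryl bromide and the single free phenol of 3 is the only nucleophile.

Step 5
Reactants: 6 ArB-CHO
Product: 8 (1R,2R)-1-ArB-2-(methoxymethoxy)but-3-en-1-ol, via O-diisopinocampheylboryl borinate 7 (not isolated)
Conditions: CH2=CHCH2OMOM, s-BuLi, THF, −78 °C; (−)-Ipc2BOMe (from (+)-α-pinene); BF3·OEt2; then 6, −78 °C; HOCH2CH2NH2, rt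
Reagents that add atoms: 3-(methoxymethoxy)prop-1-ene, C=CCOCOC
Why: Brown asymmetric alkoxyallylboration, in which the (Z)-γ-alkoxyallylborane reacts through a closed chair transition state so that the Z geometry gives the syn (threo) diol monoether and the isopinocampheyl groups direct attack to the Si face of the aldehyde, setting both new stereocentres as 1R,2R with the future C3 oxygen already protected and the future C4 masked as a vinyl group.

Step 6
Reactants: 9 1,3-bis(benzyloxy)-5-bromobenzene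
Product: 10 1,3-bis(benzyloxy)-5-iodobenzene
Conditions: NaI (2 equiv), CuI (5 mol%), trans-N,N'-dimethylcyclohexane-1,2-diamine (10 mol%), dioxane, 110 °C
Reagents that add atoms: sodium iodide, [Na+].[I-]
Why: Copper-catalysed aromatic Finkelstein halogen exchange, driven by precipitation of NaBr, which supplies the iodide that couples with alcohols far more readily than the bromide.

Step 7
Reactants: 8 (1R,2R)-1-ArB-2-(methoxymethoxy)but-3-en-1-ol; 10 1,3-bis(benzyloxy)-5-iodobenzene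
Product: 11 (1R,2R)-1-ArB-1-[3,5-bis(benzyloxy)phenoxy]-2-(methoxymethoxy)but-3-ene
Conditions: CuI (20 mol%), 3,4,7,8-tetramethyl-1,10-phenanthroline (40 mol%), Cs2CO3 (2 equiv), 10 (3 equiv), 4 Å MS, toluene, 100 °C
Reagents that add atoms: none
Why: Ullmann-type copper-catalysed C–O coupling of a secondary alcohol with an aryl iodide, in which the carbinol C–O bond is never broken so the benzylic centre keeps its R configuration, while the neighbouring oxygen carries an acetal that cannot migrate to the alkoxide and the substrate has no enolizable or acyl group.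

Step 8
Reactants: 11 (1R,2R)-1-ArB-1-[3,5-bis(benzyloxy)phenoxy]-2-(methoxymethoxy)but-3-ene
Product: 12 (1R,2R)-1-ArB-1-[3,5-bis(benzyloxy)phenoxy]but-3-en-2-ol
Conditions: ZnBr2 (1 equiv), n-PrSH (2 equiv), CH2Cl2, 0 °C
Reagents that add atoms: none
Why: Lewis acid–thiol cleavage of the MOM acetal, in which propanethiol captures the methoxymethyl cation before it can alkylate the phloroglucinol-type ring, under conditions that benzyl ethers, the TMSE ester and the benzylic aryl ether should tolerate.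

Step 9
Reactants: 12 (1R,2R)-1-ArB-1-[3,5-bis(benzyloxy)phenoxy]but-3-en-2-ol; 13 3,4,5-tris(benzyloxy)benzoic acid
Product: 15 (1R,2R)-1-ArB-1-[3,5-bis(benzyloxy)phenoxy]but-3-en-2-yl 3,4,5-tris(benzyloxy)benzoate, via acid chloride 14 (not isolated)
Conditions: 13, (COCl)2, DMF (cat.), CH2Cl2, 0 °C → rt; then 12, Et3N, DMAP (cat.), CH2Cl2, 0 °C → rt
Reagents that add atoms: none
Why: DMAP-catalysed acylation of the only free hydroxyl with the acid chloride made in the flask, which puts the C3 gallate in place at a stage with no neighbouring hydroxyl to migrate to and touches no stereocentre.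

Step 10
Reactants: 15 (1R,2R)-1-ArB-1-[3,5-bis(benzyloxy)phenoxy]but-3-en-2-yl 3,4,5-tris(benzyloxy)benzoate
Product: 17 (2S,3R)-3-ArB-3-[3,5-bis(benzyloxy)phenoxy]-1-oxopropan-2-yl 3,4,5-tris(benzyloxy)benzoate, via vicinal diol 16 (not isolated)
Conditions: OsO4 (2 mol%), NaIO4 (4 equiv), 2,6-lutidine (2 equiv), dioxane/H2O (3:1), rt
Reagents that add atoms: osmium tetroxide, O=[Os](=O)(=O)=O; sodium periodate, [Na+].[O-]I(=O)(=O)=O
Why: Lemieux–Johnson oxidative cleavage of the terminal alkene, which delivers the α-acyloxy aldehyde under non-basic conditions so that the α-stereocentre and the β-aryloxy group are not endangered; the crude aldehyde is used at once.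

Step 11
Reactants: 18 (−)-epigallocatechin
Product: 19 (2R,3R)-5,7-bis(benzyloxy)-2-[3,4,5-tris(benzyloxy)phenyl]chroman-3-ol
Conditions: BnBr (5.5 equiv), K2CO3, DMF, −10 °C → rt, argon
Reagents that add atoms: benzyl bromide, BrCc1ccccc1
Why: Williamson etherification of the five phenols under carbonate conditions, which leave the aliphatic 3-hydroxyl alone and are mild enough to avoid base-induced epimerization at C2.

Step 12
Reactants: 19 (2R,3R)-5,7-bis(benzyloxy)-2-[3,4,5-tris(benzyloxy)phenyl]chroman-3-ol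
Product: 20 (2R,3R)-8-bromo-5,7-bis(benzyloxy)-2-[3,4,5-tris(benzyloxy)phenyl]chroman-3-ol
Conditions: NBS (1.0 equiv), CH2Cl2, −78 °C → 0 °C
Reagents that add atoms: N-bromosuccinimide, O=C1CCC(=O)N1Br
Why: Electrophilic aromatic bromination of ring A, which for 5,7-di-O-benzyl flavan-3-ols is known to occur at C8, ring B being far less nucleophilic.

Step 13
Reactants: 20 (2R,3R)-8-bromo-5,7-bis(benzyloxy)-2-[3,4,5-tris(benzyloxy)phenyl]chroman-3-ol
Product: 21 (2R,3R)-8-bromo-3-(tert-butyldimethylsilyloxy)-5,7-bis(benzyloxy)-2-[3,4,5-tris(benzyloxy)phenyl]chroman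
Conditions: TBSOTf, 2,6-lutidine, CH2Cl2, 0 °C
Reagents that add atoms: tert-butyldimethylsilyl triflate, CC(C)(C)[Si](C)(C)OS(=O)(=O)C(F)(F)F
Why: Silylation of the axial 3-hydroxyl as a TBS ether, which withstands tert-butyllithium and the Lewis acid of the ring closure and is later removed together with the TMSE ester by fluoride.

Step 14
Reactants: 21 (2R,3R)-8-bromo-3-(tert-butyldimethylsilyloxy)-5,7-bis(benzyloxy)-2-[3,4,5-tris(benzyloxy)phenyl]chroman; 17 (2S,3R)-3-ArB-3-[3,5-bis(benzyloxy)phenoxy]-1-oxopropan-2-yl 3,4,5-tris(benzyloxy)benzoate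
Product: 24 (1R,2R)-1-ArB-1-[3,5-bis(benzyloxy)phenoxy]-3-hydroxy-3-(lower flavan-8-yl)propan-2-yl 3,4,5-tris(benzyloxy)benzoate as both carbinol epimers, via 8-lithioflavan 22 (not isolated), via 8-dichloroceriumflavan 23 (not isolated)
Conditions: 21 (1.3 equiv), t-BuLi (2.6 equiv), THF, −78 °C; CeCl3 (1.4 equiv), −78 °C; then 17, −78 °C; AcOH, −78 °C
Reagents that add atoms: none
Why: Bromine–lithium exchange, transmetalation and organocerium 1,2-addition, in which the weakly basic, carbonyl-selective arylcerium should add to the aldehyde without enolizing it or attacking the two aryl esters, the cold acetic acid quench should prevent galloyl migration, and the new carbinol centre needs no control because both epimers give the same cation.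

Step 15
Reactants: 24 open-chain carbinol (C2 aryl ether, C3 gallate, C4 carbinol bearing the lower flavan)
Product: 25 (2R,3R,4R)-5,7-bis(benzyloxy)-2-ArB-4-[(2R,3R)-5,7-bis(benzyloxy)-3-(tert-butyldimethylsilyloxy)-2-(3,4,5-tris(benzyloxy)phenyl)chroman-8-yl]chroman-3-yl 3,4,5-tris(benzyloxy)benzoate
Conditions: TMSOTf (20 mol%), 4 Å MS, CH2Cl2 (0.005 M), −78 → −40 °C; Et3N
Reagents that add atoms: none
Why: TMSOTf ionizes the C4 carbinol of either epimer to a benzylic cation delocalized into lower ring A (5,7-dibenzyloxy groups and the pyran oxygen) and reversibly bridged by the carbonyl oxygen of the C3 gallate as a 2-aryl-1,3-dioxolan-2-ylium ion, and the 3,5-dibenzyloxyphenyl ether on the C2 oxygen attacks C4 with one of its two equivalent ortho carbons and rearomatizes by proton loss, which regenerates the acid. The closest known reactions are the acid-catalysed Friedel–Crafts cyclization of 3-aryloxy-1-arylpropan-1-ols to 4-arylchromans and the Lewis acid-mediated C4 substitution of flavan-3-ol esters with neighbouring acyloxy participation. Upper ring C closes as a six-membered ring in which the arene π bond C4a–C8a becomes part of the ring (endo with respect to the arene) while the leaving group departs outside it (exo with respect to the cationic carbon). The new stereocentre C4 is controlled by the C3 acyloxy group: the more stable bridged ion carries the lower aryl group trans to the C2 substituent on the five-membered ring, the arene opens it from the rear, and allylic 1,3-strain in the open cation (C3–H eclipsing the C4–aryl bond) exposes the same face, so the lower flavan ends up trans to the C3 oxygen (4R). The step needs this 3,4-trans outcome, ionization at C4 and not at the benzylic C2 ether, and six-ring closure in preference to attack by other arenes; the far better stabilization of the C4 cation by the trioxygenated ring, the symmetry and high nucleophilicity of the phloroglucinol-type ether, and high dilution should secure them.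

Step 16
Reactants: 25 protected 4→8 dimer (upper 3-O-gallate, lower 3-O-TBS, TMSE ester)
Product: 26 hydroxy acid (lower 3-hydroxyl and bridging carboxylic acid free)
Conditions: Bu4NF (5 equiv), THF, 0 °C → rt; AcOH
Reagents that add atoms: none
Why: Fluoride-induced cleavage of the silyl ether and β-elimination of the TMSE ester in one operation, to which the hindered secondary gallate and the benzyl ethers are inert.

Step 17
Reactants: 26 hydroxy acid
Product: 28 pentadeca-O-benzyl macrolactone, via mixed anhydride 27 (not isolated)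
Conditions: 2-methyl-6-nitrobenzoic anhydride (1.5 equiv), DMAP (6 equiv), CH2Cl2 (0.001 M), slow addition, rt → 40 °C
Reagents that add atoms: none
Why: Shiina macrolactonization, in which DMAP attacks the unhindered galloyl carbonyl of the mixed anhydride and the acylpyridinium is captured by the lower 3-hydroxyl under high dilution with retention at the carbinol carbon, closing the 16-membered lactone that the natural product shows to be accessible.

Step 18
Reactants: 28 pentadeca-O-benzyl macrolactone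
Product: 29 CNP0601265.1
Conditions: H2 (1 atm), Pd(OH)2/C, THF/MeOH (1:1), rt
Reagents that add atoms: none
Why: Hydrogenolysis of all fifteen benzyl ethers, under which the interflavan C–C bond, the diaryl ether, the two esters and the pyran C–O bonds of benzylated proanthocyanidin gallates are expected to stay intact.

**Compound list**

1 | gallic acid (3,4,5-trihydroxybenzoic acid) | OC(=O)c1cc(O)c(O)c(O)c1 | starting material
2 | 2-(trimethylsilyl)ethyl 3,4,5-trihydroxybenzoate | C[Si](C)(C)CCOC(=O)c1cc(O)c(O)c(O)c1 | intermediate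
3 | 2-(trimethylsilyl)ethyl 3,4-bis(benzyloxy)-5-hydroxybenzoate | C[Si](C)(C)CCOC(=O)c1cc(O)c(OCc9ccccc9)c(OCc9ccccc9)c1 | intermediate
4 | 3,4,5-tris(benzyloxy)benzaldehyde | O=Cc1cc(OCc9ccccc9)c(OCc9ccccc9)c(OCc9ccccc9)c1 | starting material
5 | 2-bromo-3,4,5-tris(benzyloxy)benzaldehyde | O=Cc1cc(OCc9ccccc9)c(OCc9ccccc9)c(OCc9ccccc9)c1Br | intermediate
6 | ArB-CHO: 2-(trimethylsilyl)ethyl 3,4-bis(benzyloxy)-5-[2,3,4-tris(benzyloxy)-6-formylphenoxy]benzoate | O=Cc1cc(OCc9ccccc9)c(OCc9ccccc9)c(OCc9ccccc9)c1Oc1cc(cc(OCc9ccccc9)c1OCc9ccccc9)C(=O)OCC[Si](C)(C)C | intermediate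
7 | bis(isopinocampheyl)borinate of alcohol 8, (1R,2R) (not isolated) | COCO[C@H](C=C)[C@H](OB([C@@H]1C[C@@H]2C[C@@H](C2(C)C)[C@H]1C)[C@@H]1C[C@@H]2C[C@@H](C2(C)C)[C@H]1C)c1cc(OCc9ccccc9)c(OCc9ccccc9)c(OCc9ccccc9)c1Oc1cc(cc(OCc9ccccc9)c1OCc9ccccc9)C(=O)OCC[Si](C)(C)C | intermediate
8 | (1R,2R)-1-ArB-2-(methoxymethoxy)but-3-en-1-ol | COCO[C@H](C=C)[C@H](O)c1cc(OCc9ccccc9)c(OCc9ccccc9)c(OCc9ccccc9)c1Oc1cc(cc(OCc9ccccc9)c1OCc9ccccc9)C(=O)OCC[Si](C)(C)C | intermediate
9 | 1,3-bis(benzyloxy)-5-bromobenzene | Brc1cc(OCc9ccccc9)cc(OCc9ccccc9)c1 | starting material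
10 | 1,3-bis(benzyloxy)-5-iodobenzene | Ic1cc(OCc9ccccc9)cc(OCc9ccccc9)c1 | intermediate
11 | (1R,2R)-1-ArB-1-[3,5-bis(benzyloxy)phenoxy]-2-(methoxymethoxy)but-3-ene | COCO[C@H](C=C)[C@H](Oc1cc(OCc9ccccc9)cc(OCc9ccccc9)c1)c1cc(OCc9ccccc9)c(OCc9ccccc9)c(OCc9ccccc9)c1Oc1cc(cc(OCc9ccccc9)c1OCc9ccccc9)C(=O)OCC[Si](C)(C)C | intermediate
12 | (1R,2R)-1-ArB-1-[3,5-bis(benzyloxy)phenoxy]but-3-en-2-ol | O[C@H](C=C)[C@H](Oc1cc(OCc9ccccc9)cc(OCc9ccccc9)c1)c1cc(OCc9ccccc9)c(OCc9ccccc9)c(OCc9ccccc9)c1Oc1cc(cc(OCc9ccccc9)c1OCc9ccccc9)C(=O)OCC[Si](C)(C)C | intermediate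
13 | 3,4,5-tris(benzyloxy)benzoic acid | OC(=O)c1cc(OCc9ccccc9)c(OCc9ccccc9)c(OCc9ccccc9)c1 | starting material
14 | 3,4,5-tris(benzyloxy)benzoyl chloride (not isolated) | ClC(=O)c1cc(OCc9ccccc9)c(OCc9ccccc9)c(OCc9ccccc9)c1 | intermediate
15 | (1R,2R)-1-ArB-1-[3,5-bis(benzyloxy)phenoxy]but-3-en-2-yl 3,4,5-tris(benzyloxy)benzoate | O=C(O[C@H](C=C)[C@H](Oc1cc(OCc9ccccc9)cc(OCc9ccccc9)c1)c1cc(OCc9ccccc9)c(OCc9ccccc9)c(OCc9ccccc9)c1Oc1cc(cc(OCc9ccccc9)c1OCc9ccccc9)C(=O)OCC[Si](C)(C)C)c1cc(OCc9ccccc9)c(OCc9ccccc9)c(OCc9ccccc9)c1 | intermediate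
16 | (1R,2R)-1-ArB-1-[3,5-bis(benzyloxy)phenoxy]-3,4-dihydroxybutan-2-yl 3,4,5-tris(benzyloxy)benzoate, both C3 epimers (not isolated) | O=C(O[C@H](C(O)CO)[C@H](Oc1cc(OCc9ccccc9)cc(OCc9ccccc9)c1)c1cc(OCc9ccccc9)c(OCc9ccccc9)c(OCc9ccccc9)c1Oc1cc(cc(OCc9ccccc9)c1OCc9ccccc9)C(=O)OCC[Si](C)(C)C)c1cc(OCc9ccccc9)c(OCc9ccccc9)c(OCc9ccccc9)c1 | intermediate
17 | (2S,3R)-3-ArB-3-[3,5-bis(benzyloxy)phenoxy]-1-oxopropan-2-yl 3,4,5-tris(benzyloxy)benzoate | O=C(O[C@H](C=O)[C@H](Oc1cc(OCc9ccccc9)cc(OCc9ccccc9)c1)c1cc(OCc9ccccc9)c(OCc9ccccc9)c(OCc9ccccc9)c1Oc1cc(cc(OCc9ccccc9)c1OCc9ccccc9)C(=O)OCC[Si](C)(C)C)c1cc(OCc9ccccc9)c(OCc9ccccc9)c(OCc9ccccc9)c1 | intermediate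
18 | (−)-epigallocatechin, (2R,3R) | O[C@@H]1Cc2c(O)cc(O)cc2O[C@@H]1c1cc(O)c(O)c(O)c1 | starting material
19 | (2R,3R)-5,7-bis(benzyloxy)-2-[3,4,5-tris(benzyloxy)phenyl]chroman-3-ol | O[C@@H]1Cc2c(OCc9ccccc9)cc(OCc9ccccc9)cc2O[C@@H]1c1cc(OCc9ccccc9)c(OCc9ccccc9)c(OCc9ccccc9)c1 | intermediate
20 | (2R,3R)-8-bromo-5,7-bis(benzyloxy)-2-[3,4,5-tris(benzyloxy)phenyl]chroman-3-ol | O[C@@H]1Cc2c(OCc9ccccc9)cc(OCc9ccccc9)c(Br)c2O[C@@H]1c1cc(OCc9ccccc9)c(OCc9ccccc9)c(OCc9ccccc9)c1 | intermediate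
21 | (2R,3R)-8-bromo-3-(tert-butyldimethylsilyloxy)-5,7-bis(benzyloxy)-2-[3,4,5-tris(benzyloxy)phenyl]chroman | CC(C)(C)[Si](C)(C)O[C@@H]1Cc2c(OCc9ccccc9)cc(OCc9ccccc9)c(Br)c2O[C@@H]1c1cc(OCc9ccccc9)c(OCc9ccccc9)c(OCc9ccccc9)c1 | intermediate
22 | 8-lithio derivative of 21 (lithium in place of bromine), (2R,3R) (not isolated) | CC(C)(C)[Si](C)(C)O[C@@H]1Cc2c(OCc9ccccc9)cc(OCc9ccccc9)c([Li])c2O[C@@H]1c1cc(OCc9ccccc9)c(OCc9ccccc9)c(OCc9ccccc9)c1 | intermediate
23 | 8-dichlorocerium derivative of 21 (CeCl2 in place of bromine), (2R,3R) (not isolated) | CC(C)(C)[Si](C)(C)O[C@@H]1Cc2c(OCc9ccccc9)cc(OCc9ccccc9)c([Ce](Cl)Cl)c2O[C@@H]1c1cc(OCc9ccccc9)c(OCc9ccccc9)c(OCc9ccccc9)c1 | intermediate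
24 | (1R,2R)-1-ArB-1-[3,5-bis(benzyloxy)phenoxy]-3-hydroxy-3-[(2R,3R)-5,7-bis(benzyloxy)-3-(tert-butyldimethylsilyloxy)-2-(3,4,5-tris(benzyloxy)phenyl)chroman-8-yl]propan-2-yl 3,4,5-tris(benzyloxy)benzoate, both C3 (carbinol) epimers | O=C(O[C@H](C(O)c5c6O[C@H](c7cc(OCc9ccccc9)c(OCc9ccccc9)c(OCc9ccccc9)c7)[C@H](O[Si](C)(C)C(C)(C)C)Cc6c(OCc9ccccc9)cc5OCc9ccccc9)[C@H](Oc1cc(OCc9ccccc9)cc(OCc9ccccc9)c1)c1cc(OCc9ccccc9)c(OCc9ccccc9)c(OCc9ccccc9)c1Oc1cc(cc(OCc9ccccc9)c1OCc9ccccc9)C(=O)OCC[Si](C)(C)C)c1cc(OCc9ccccc9)c(OCc9ccccc9)c(OCc9ccccc9)c1 | intermediate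
25 | (2R,3R,4R)-5,7-bis(benzyloxy)-2-ArB-4-[(2R,3R)-5,7-bis(benzyloxy)-3-(tert-butyldimethylsilyloxy)-2-(3,4,5-tris(benzyloxy)phenyl)chroman-8-yl]chroman-3-yl 3,4,5-tris(benzyloxy)benzoate | O=C(O[C@@H]1[C@@H](c5c6O[C@H](c7cc(OCc9ccccc9)c(OCc9ccccc9)c(OCc9ccccc9)c7)[C@H](O[Si](C)(C)C(C)(C)C)Cc6c(OCc9ccccc9)cc5OCc9ccccc9)c3c(OCc9ccccc9)cc(OCc9ccccc9)cc3O[C@@H]1c1cc(OCc9ccccc9)c(OCc9ccccc9)c(OCc9ccccc9)c1Oc1cc(cc(OCc9ccccc9)c1OCc9ccccc9)C(=O)OCC[Si](C)(C)C)c1cc(OCc9ccccc9)c(OCc9ccccc9)c(OCc9ccccc9)c1 | intermediate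
26 | hydroxy acid: compound 25 with the lower 3-hydroxyl free and the TMSE ester cleaved to the carboxylic acid, (2R,3R,4R) upper and (2R,3R) lower | O=C(O[C@@H]1[C@@H](c5c6O[C@H](c7cc(OCc9ccccc9)c(OCc9ccccc9)c(OCc9ccccc9)c7)[C@H](O)Cc6c(OCc9ccccc9)cc5OCc9ccccc9)c3c(OCc9ccccc9)cc(OCc9ccccc9)cc3O[C@@H]1c1cc(OCc9ccccc9)c(OCc9ccccc9)c(OCc9ccccc9)c1Oc1cc(cc(OCc9ccccc9)c1OCc9ccccc9)C(=O)O)c1cc(OCc9ccccc9)c(OCc9ccccc9)c(OCc9ccccc9)c1 | intermediate
27 | mixed anhydride of acid 26 and 2-methyl-6-nitrobenzoic acid (not isolated) | O=C(O[C@@H]1[C@@H](c5c6O[C@H](c7cc(OCc9ccccc9)c(OCc9ccccc9)c(OCc9ccccc9)c7)[C@H](O)Cc6c(OCc9ccccc9)cc5OCc9ccccc9)c3c(OCc9ccccc9)cc(OCc9ccccc9)cc3O[C@@H]1c1cc(OCc9ccccc9)c(OCc9ccccc9)c(OCc9ccccc9)c1Oc1cc(cc(OCc9ccccc9)c1OCc9ccccc9)C(=O)OC(=O)c1c(C)cccc1[N+](=O)[O-])c1cc(OCc9ccccc9)c(OCc9ccccc9)c(OCc9ccccc9)c1 | intermediate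
28 | pentadeca-O-benzyl macrolactone (the target with all fifteen phenols as benzyl ethers), (2R,3R,4R) upper and (2R,3R) lower | O=C(O[C@@H]1[C@@H]2c3c(OCc9ccccc9)cc(OCc9ccccc9)cc3O[C@@H]1c1cc(OCc9ccccc9)c(OCc9ccccc9)c(OCc9ccccc9)c1Oc1cc(cc(OCc9ccccc9)c1OCc9ccccc9)C(=O)O[C@@H]1Cc3c(OCc9ccccc9)cc(OCc9ccccc9)c2c3O[C@@H]1c1cc(OCc9ccccc9)c(OCc9ccccc9)c(OCc9ccccc9)c1)c1cc(OCc9ccccc9)c(OCc9ccccc9)c(OCc9ccccc9)c1 | intermediate
29 | CNP0601265.1: (−)-epigallocatechin 3-O-gallate-(4β→8)-(−)-epigallocatechin in which C2' of upper ring B is joined through an ether oxygen to C3 of the galloyl group that esterifies the lower 3-hydroxyl (16-membered lactone) | O=C(O[C@@H]1[C@@H]2c3c(O)cc(O)cc3O[C@@H]1c1cc(O)c(O)c(O)c1Oc1cc(cc(O)c1O)C(=O)O[C@@H]1Cc3c(O)cc(O)c2c3O[C@@H]1c1cc(O)c(O)c(O)c1)c1cc(O)c(O)c(O)c1 | target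

**Step count**

Total step count: 18. Longest linear sequence: 13 steps (1 → 2 → 3 → 6 → 8 → 11 → 12 → 15 → 17 → 24 → 25 → 26 → 28 → 29; steps 1, 2, 4, 5, 7, 8, 9, 10, 14, 15, 16, 17, 18).

**Steps most likely to fail**

Step 7 (O-arylation of the crowded benzylic alcohol). The hindered secondary alkoxide may couple so slowly at copper that reduction of the aryl iodide and oxidation of the carbinol take over. The fallback sets out from 8 and comes back at 11, and makes the C–O bond by substitution at carbon instead of arylation at oxygen. A Mitsunobu reaction of 8 with 4-nitrobenzoic acid (PPh3, DIAD, toluene, 0 °C → rt) inverts the carbinol and gives (1S,2R)-1-ArB-2-(methoxymethoxy)but-3-en-1-yl 4-nitrobenzoate F1. Brief methanolysis (K2CO3, MeOH/THF, 0 °C) frees (1S,2R)-1-ArB-2-(methoxymethoxy)but-3-en-1-ol F2. A second Mitsunobu reaction of F2 with commercial 3,5-bis(benzyloxy)phenol inverts the centre again and delivers 11.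

Step 14 (arylcerium addition to the α-galloyloxy aldehyde). The organometallic may deprotonate the aldehyde, with loss of the β-aryloxide, or the galloyl group may wander onto the new alkoxide before the quench. The fallback sets out from 12 and comes back at 24; it carries the C3 oxygen as a silyl ether through the C–C bond formation and brings in the gallate afterwards. Silylation of 12 (TESCl, imidazole, DMF) gives (1R,2R)-1-ArB-1-[3,5-bis(benzyloxy)phenoxy]-2-(triethylsilyloxy)but-3-ene F3. Lemieux–Johnson cleavage as in step 10 gives (2S,3R)-3-ArB-3-[3,5-bis(benzyloxy)phenoxy]-2-(triethylsilyloxy)propanal F4. Addition of the 8-lithio flavan 22 at −78 °C gives the C3-O-TES carbinol F5 as both epimers. Buffered HF·pyridine (pyridine, THF, 0 °C), which leaves the TBS ether and the TMSE ester alone, gives the 2,3-diol F6. Acylation of the less hindered C3 hydroxyl of F6 with acid chloride 14 (Et3N, DMAP, CH2Cl2, −20 °C) gives 24; the carbinol next to the doubly ortho-substituted ring is the slower site.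

Step 17 (macrolactonization). The rigid dimer may not bring the activated acid and the axial lower hydroxyl together, so that intermolecular acylation and oligomer formation win. The fallback sets out from 24 and comes back at 28; it closes the macrocycle on the flexible open chain and closes ring C afterwards. Bu4NF (THF, 0 °C → rt) converts 24 into the open-chain hydroxy acid F7. Shiina lactonization under high dilution onto the lower 3-hydroxyl gives the macrolactone with ring C still open, F8. The TMSOTf cyclization of step 15, run on F8, then closes C4–C4a inside the macrocycle and gives 28.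

Further compounds
F1 | step 7 | (1S,2R)-1-ArB-2-(methoxymethoxy)but-3-en-1-yl 4-nitrobenzoate | COCO[C@H](C=C)[C@@H](OC(=O)c1ccc(cc1)[N+](=O)[O-])c1cc(OCc9ccccc9)c(OCc9ccccc9)c(OCc9ccccc9)c1Oc1cc(cc(OCc9ccccc9)c1OCc9ccccc9)C(=O)OCC[Si](C)(C)C
F2 | step 7 | (1S,2R)-1-ArB-2-(methoxymethoxy)but-3-en-1-ol | COCO[C@H](C=C)[C@@H](O)c1cc(OCc9ccccc9)c(OCc9ccccc9)c(OCc9ccccc9)c1Oc1cc(cc(OCc9ccccc9)c1OCc9ccccc9)C(=O)OCC[Si](C)(C)C
F3 | step 14 | (1R,2R)-1-ArB-1-[3,5-bis(benzyloxy)phenoxy]-2-(triethylsilyloxy)but-3-ene | CC[Si](CC)(CC)O[C@H](C=C)[C@H](Oc1cc(OCc9ccccc9)cc(OCc9ccccc9)c1)c1cc(OCc9ccccc9)c(OCc9ccccc9)c(OCc9ccccc9)c1Oc1cc(cc(OCc9ccccc9)c1OCc9ccccc9)C(=O)OCC[Si](C)(C)C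
F4 | step 14 | (2S,3R)-3-ArB-3-[3,5-bis(benzyloxy)phenoxy]-2-(triethylsilyloxy)propanal | CC[Si](CC)(CC)O[C@H](C=O)[C@H](Oc1cc(OCc9ccccc9)cc(OCc9ccccc9)c1)c1cc(OCc9ccccc9)c(OCc9ccccc9)c(OCc9ccccc9)c1Oc1cc(cc(OCc9ccccc9)c1OCc9ccccc9)C(=O)OCC[Si](C)(C)C
F5 | step 14 | (1R,2R)-1-ArB-1-[3,5-bis(benzyloxy)phenoxy]-3-[(2R,3R)-5,7-bis(benzyloxy)-3-(tert-butyldimethylsilyloxy)-2-(3,4,5-tris(benzyloxy)phenyl)chroman-8-yl]-2-(triethylsilyloxy)propan-3-ol, both carbinol epimers | CC[Si](CC)(CC)O[C@H](C(O)c5c6O[C@H](c7cc(OCc9ccccc9)c(OCc9ccccc9)c(OCc9ccccc9)c7)[C@H](O[Si](C)(C)C(C)(C)C)Cc6c(OCc9ccccc9)cc5OCc9ccccc9)[C@H](Oc1cc(OCc9ccccc9)cc(OCc9ccccc9)c1)c1cc(OCc9ccccc9)c(OCc9ccccc9)c(OCc9ccccc9)c1Oc1cc(cc(OCc9ccccc9)c1OCc9ccccc9)C(=O)OCC[Si](C)(C)C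
F6 | step 14 | (1R,2R)-1-ArB-1-[3,5-bis(benzyloxy)phenoxy]-3-[(2R,3R)-5,7-bis(benzyloxy)-3-(tert-butyldimethylsilyloxy)-2-(3,4,5-tris(benzyloxy)phenyl)chroman-8-yl]propane-2,3-diol, both C3 epimers | O[C@H](C(O)c5c6O[C@H](c7cc(OCc9ccccc9)c(OCc9ccccc9)c(OCc9ccccc9)c7)[C@H](O[Si](C)(C)C(C)(C)C)Cc6c(OCc9ccccc9)cc5OCc9ccccc9)[C@H](Oc1cc(OCc9ccccc9)cc(OCc9ccccc9)c1)c1cc(OCc9ccccc9)c(OCc9ccccc9)c(OCc9ccccc9)c1Oc1cc(cc(OCc9ccccc9)c1OCc9ccccc9)C(=O)OCC[Si](C)(C)C
F7 | step 17 | open-chain hydroxy acid: compound 24 with the lower 3-hydroxyl free and the TMSE ester cleaved to the carboxylic acid, both carbinol epimers | O=C(O[C@H](C(O)c5c6O[C@H](c7cc(OCc9ccccc9)c(OCc9ccccc9)c(OCc9ccccc9)c7)[C@H](O)Cc6c(OCc9ccccc9)cc5OCc9ccccc9)[C@H](Oc1cc(OCc9ccccc9)cc(OCc9ccccc9)c1)c1cc(OCc9ccccc9)c(OCc9ccccc9)c(OCc9ccccc9)c1Oc1cc(cc(OCc9ccccc9)c1OCc9ccccc9)C(=O)O)c1cc(OCc9ccccc9)c(OCc9ccccc9)c(OCc9ccccc9)c1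
F8 | step 17 | macrolactone of F7 (bridging galloyl carbonyl on the lower 3-oxygen) with upper ring C still open, both carbinol epimers | O=C(O[C@H](C(O)c5c6O[C@H](c7cc(OCc9ccccc9)c(OCc9ccccc9)c(OCc9ccccc9)c7)[C@H]8Cc6c(OCc9ccccc9)cc5OCc9ccccc9)[C@H](Oc1cc(OCc9ccccc9)cc(OCc9ccccc9)c1)c1cc(OCc9ccccc9)c(OCc9ccccc9)c(OCc9ccccc9)c1Oc1cc(cc(OCc9ccccc9)c1OCc9ccccc9)C(=O)O8)c1cc(OCc9ccccc9)c(OCc9ccccc9)c(OCc9ccccc9)c1
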